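At early times no gas is dissolved, so the flask waits on the crossing from the gas phase; the question is how the substrate divides once gas arrives.

substrate 0.20 M; gas phase 44 mM (held); free catalyst 0.067 mol%; time 2.0 min

    gas phase ⇌ dissolved gas, rate k1*(csat - [dissolved gas]) (k1 = 0.055 /s, csat = 44 mM)
    substrate + dissolved gas + free catalyst → free catalyst + target (k2 = 27000 /M²/s)
    substrate + dissolved gas → uncatalysed product (k3 = 0.48 /M/s)
    dissolved gas + free catalyst → spent catalyst (k4 = 0.87 /M/s)

- amount of target at 2.0 min, in percent of the substrate charged
- concentration of dissolved gas in solution at 2.0 min, in percent of saturation

- at the start none of the gas is dissolved
- run time (flask): 2.0 min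

How does the substrate divide? Both reactions take substrate and dissolved gas once each, so those concentrations cancel from the ratio of their rates. What stays is 7.54 at the charge: the selectivity ratio, the catalysed constant times c(free catalyst) over the uncatalysed constant. The target's share of what reacts therefore starts at 88.3%.

Does the ratio drift? Yes, as c(free catalyst) falls, and dissolved gas is what removes free catalyst.

How much dissolved gas stands in the flask? The catalysed step alone, the other concentrations as charged, halves it in 0.96 s, faster than the crossing's half-time of 12.6 s, so I put supply and consumption in balance at a low c(dissolved gas) of about 2.77 mM. Holding that level up to 2.0 min, I reckon 74.9% of the free catalyst surviving, a ratio of 5.65 and a share of 85.0%.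

And when the substrate thins? That balance then fails. The crossing can deliver up to 145% of the charge by 2.0 min into a solution kept empty, more than the substrate takes, so I expect c(dissolved gas) to climb late, and my surviving catalyst is a figure for the starved stretch. I commit to a yield somewhat below 85.0% and to a saturation well above 6.29%, without a closer hand figure.

The forecast says 83% and 67%, holding that “the uncatalysed route and a few percent of unreacted substrate hold the yield” there.

The simulation gives 82.5% and 66.4%.

In this flask at 2.00 min, the catalysed step uses substrate 2.6 times as fast as the uncatalysed one, which is the starting ratio times the 34.0% of catalyst still free, and lower than my starved 5.65. Dissolved gas then stands at 0.0292 M, and target at 82.5% against 13.9% uncatalysed product. The neighbouring flask with 0.050 M substrate at the same loading starts from a lower ratio, 1.88, and it ends with 46.0% target against 47.7% uncatalysed product.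

(The constants come from no measurement; the run is a simulation.)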